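**The question.** How much Z stands in the larch flask at 6.0 d, and can any option still add to it?

all flasks: G 0.050 M; E 0.01 mol%
- larch: temperature 5 °C; the very flask that is asked about, followed so far
- birch: temperature 11 °C; run made earlier
- flask: temperature 5 °C; time 6.0 d

| run | time / h | Z / % | G / % |
|---|---|---|---|
| larch | 6.00 | 46.2 | 3.5 |
| larch | 12.0 | 48.6 | 0.4 |
| larch | 25.0 | 49.2 | 0 |
| larch | 50.0 | 48.5 | 0 |
| larch | 96.0 | 48.4 | 0 |
| birch | 6.00 | 32.2 | 6.6 |
| birch | 12.0 | 32.8 | 3.1 |
| birch | 25.0 | 32.4 | 2.6 |
| birch | 50.0 | 33.1 | 0.5 |
| birch | 96.0 | 31.9 | 0.8 |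

(standard deviation of a reading: 0.5 percentage points)

- Monday's: at 6.0 d take out 90% of the Z then present, then wait 40 h
- Saturday's: at 6.0 d raise the temperature by 15 K, then wait 40 h
- Wednesday's: change nothing and wait 40 h more
- Friday's: at 6.0 d add E, 100% of the amount charged, then wait 40 h

* Z, in percent of the G first charged, at 6.0 d
* the option that brings most further Z ("none" if no option brings more than 2 percentage points) (Monday's / Saturday's / Wednesday's / Friday's / none)
* Z present, with what was taken out counted in, in percent of the G first charged, after Saturday's
* Z present, with what was taken out counted in, in percent of the G first charged, after Wednesday's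

- percentages count the G that a species holds: one Q counts as two
- Z that was removed still counts
- reactions considered so far: E -> X; G + E <-> J; J -> E + Z; E + Z -> D; 2 G -> Q
- additions bring no volume worth counting

**Two exits.** In the larch run, G reads 0% by 25.0 h, and Z stays flat from 12.0 h onward, with a mean of 48.7%. The reactions considered give G two ways out: the enzyme round makes Z, and the pairing of G makes Q. So we need two amounts, the G that became Z and the G that became Q. Their ratio, here 0.948, we call the split, a selectivity factor.

**Why concentration.** The pairing goes with the square of G, but at a given E the enzyme round rises at most with its first power. So at a given E lower G favours Z, and since both exits draw on G, the split is made while G lasts. The larch flask waits far longer than G lasted, so we commit to 48.7% of Z at 6.0 d and expect no option to pass 2 percentage points.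

**The forecast.** The forecast gives 48.7% (from 48.2% to 49.2%), 48.7% after Saturday's, 48.7% after Wednesday's, and as best option none: “Fresh enzyme, heat, removing Z or waiting therefore have nothing to convert.”

**The result.** The larch flask gives 48.5% at 6.0 d, with G at 0%. Saturday's ends at 48.5%, Wednesday's at 48.5%, and the best option is none.

    E → X (k = 0.0230 h⁻¹, Ea = 286 kJ mol⁻¹)
    G + E ⇌ J (K = 38.0 M⁻¹, k = 2.20 × 10⁷ M⁻¹ h⁻¹, Ea = 34.0 kJ mol⁻¹, ΔH = −90.0 kJ mol⁻¹)
    J → E + Z (k = 3200 h⁻¹, Ea = 65.0 kJ mol⁻¹)
    E + Z → D (k = 1.50 M⁻¹ h⁻¹, Ea = 58.0 kJ mol⁻¹)
    2 G → Q (k = 8.30 M⁻¹ h⁻¹, Ea = 48.0 kJ mol⁻¹)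
    (constants at 5 °C)

**Where G went.** The larch flask's split comes to 0.942, and the main reason for the shortfall is the pairing: the same run without it holds 99.9% of Z, not 48.5%. In the neighbour flask with 0.020 M of G at the same loading, E falls along with G, and the split rises to 1.21. That neighbour ends at 54.7% of Z.

The numbers in the tables stem from a simulated flask from invented constants; the scatter is artificial.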